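(All runs are simulated for substances that don't exist, and the scatter is random.)

Ring grows slowly in Tuesday's run, then nearly stops while much starting material remains.

| flask | starting material | protic impurity | remark | time |
|---|---|---|---|---|
| Tuesday's | 20 mM (fed, over 2.5 h) | 3 mM | run made earlier; the fed solution adds 0.25 times the starting volume |  |
| flask | 10 mM (fed, over 2.5 h) | 3.00 mM | the fed solution adds 0.25 times the starting volume | 8.0 d |

Tuesday's run (percent of the starting material charged)

| time / h | ring / % | starting material / % |
|---|---|---|
| 1.50 | 1.3 | 53.0 |
| 2.50 | 3.7 | 82.0 |
| 4.00 | 6.5 | 62.0 |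
| 5.00 | 9.2 | 56.3 |
| 8.00 | 11.7 | 48.2 |
| 12.0 | 17.3 | 42.7 |
| 20.0 | 18.4 | 35.5 |

(each reading ± 1 percentage point)

- every charge counts on the volume at the start, and the solution that is fed holds the whole dose
- what was read earlier has a scatter of 1 percentage point, one standard deviation
- percentages count the whole charge, also what has not yet gone in

- the best time, 8.0 d at the latest, for ring
- the amount of ring, in percent of the starting material charged, at that time
- the first time at which ring reaches 5.6%, in the same percent, in d

Two half-lives can be read from Tuesday's run. From 2.50 h to 5.00 h, ring gains 5.5 percentage points on a mean of 69.2% starting material. Starting material therefore goes to ring at about 0.0318 h⁻¹, a half-life h_F of 0.908 d. From 12.0 h to 20.0 h, that rate should make 10 points of ring, but ring gains 1.1 points. The gap counts as ring lost, at 0.0620 h⁻¹, a half-life h_R of 0.466 d. Take ring as the intermediate between two first-order steps: its peak falls where making equals losing. The reading h_R/h_F, 0.513, is then the peak ratio ρ, ring over starting material at the peak. It carries the scatter of the readings.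

The forecast gives 19.5% of ring at 1.3 d, with 5.6% reached at 0.14 d. It reads the stall as “a reversible ring closure”.

The flask gives 18.7% at 1.05 d, and 5.6% at 0.142 d.

    starting material → ring (k = 0.0330 h⁻¹)
    2 starting material ⇌ open dimer (K = 33.0 L mol⁻¹, k = 5.30 L mol⁻¹ h⁻¹)
    ring → over-reaction product (k = 0.0510 h⁻¹)
    starting material + protic impurity → quenched substrate (k = 34.0 L mol⁻¹ h⁻¹)

At 1.05 d, the flask holds 18.7% ring beside 28.9% starting material, a ratio of 0.647 against the 0.513 read from Tuesday's run. Ring's half-life toward over-reaction product, 0.57 d, is shorter than the 0.88 d of starting material toward ring, a ratio of 0.648.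

The neighbour flask with 12 mM of protic impurity has the same two steps, so ρ ties its ring peak to the starting material standing then. Its computed best is 7.99%, lower than the flask's 18.7%.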